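## Analysis of the target

Target 17 is an achiral diaryl ether with no stereocentres. Ring A carries a1 OMe, a2 H, a3 CO2H, a4 ether oxygen, a5 OH and a6 Cl. Ring B carries b1 ether oxygen, b2 H, b3 CH3, b4 H, b5 OH and b6 CO2H. The ether links a4, flanked by a carboxyl and a hydroxyl, to b1, flanked by a carboxyl, so the C–O–C bond is tri-ortho-substituted and poorly suited to a late cross-coupling. Ring B is the easy half: it is the substitution pattern of the commercial symmetric ester 1. Ring A is the hard half. Its chlorine sits on a6 between two oxygens, where electrophilic chlorination of a finished arene does not go (a2, para to the a5 oxygen, and the electron-rich ring B would compete). Its two meta oxygens must also end up different, OMe on a1 and OH on a5. Sensitive points are the 2,6-dioxygenated benzoic acid of ring B (decarboxylation with heat or strong acid), the aryl chloride (reductive conditions) and the free phenols (over-halogenation). The route rests on one feature of ring A: the oxygens on a1 and a5 are 1,3 with chlorine on a6 between them, which is the pattern of a 2-chlorocyclohexane-1,3-dione. In that dione a4 (bearing the aryloxy group) is alpha to the a5 carbonyl, and a3 (bearing the carboxyl) is the beta carbon of a butenedioate.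

## Retrosynthetic reasoning

**17 to 15.** The last two operations only release functional groups. Cutting the O–CH3 bond of the a3 ester leads back to 16, and cutting the O–benzyl bond on b5 leads back to 15. The b5 phenol stays protected until then because a free resorcinol-type ring B would not survive the two halogenations. The b6 carboxyl is already free in 15, so only the unhindered a3 ester has to be hydrolysed at the end.

**15 to 12.** Ring A of 15 is taken back to the cyclohexenone 12 by returning two hydrogens to a4 and a3. The forward step must aromatize without a4 losing its oxygen. In 12 the aryloxide is beta to the a3 ester and would be expelled by any base strong enough to make the ester enolate. The answer is to place a better leaving group on the ring first: the silyl dienol ether 13 is brominated to 14, in which bromide is lost in preference to aryloxide.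

**12 to 10.** The a6–Cl bond is cut to give 11, and the a1–OCH3 bond is cut to give dione 10. Both bonds are made on the non-aromatic ring because it offers selectivity the arene lacks. In 11 the carbon a6 is the nucleophilic centre of a vinylogous ester and is by far the most reactive site toward an electrophilic chlorine source. In 10 the two carbonyls are different: a5 has the aryloxy-bearing a4 as neighbour, a1 has a methylene, so acid-catalysed etherification should choose a1.

**10 to 7 and 8.** This is the key disconnection. Bonds a4–a3 and a6–a1 are cut, which divides ring A into the three-carbon ketone unit of 7 (a4, a5, a6) and the butenedioate 8 (a3, a2, a1 and the a3 ester). The cut is made here because a3 ends up alpha to an ester and can therefore be the electrophilic carbon toward a4. This solves the 1,4 relation between the ester carbonyl and the a5 oxygen with ordinary enolate polarity. Forward, the step has to make a Michael bond through the oxygenated carbon of 7 and then a Claisen bond from the methyl group to the distal ester, passing through the open-chain adduct 9.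

**7 to 1.** In 7 the b6 carboxyl is deliberately a free acid. An ester at b6 would sit five atoms from the aryloxymethylene enolate and would be acylated intramolecularly to a benzofuran-3-one (the usual fate of salicylate-derived aryloxy ketones in base) before 8 could react. A carboxylate cannot be acylated. For the same reason the ketone of 7 is unveiled only after the ester has gone. The C=O of 7 is traced back to the alkene of 5 (oxidative cleavage through diol 6), acid 5 to ester 4 (saponification with no enolizable ketone present), and 4 to phenol 2 and the allylic chloride 3, a masked acetonyl unit. Phenol 2 comes from the symmetric diol 1 by a single O-benzylation.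

## Alternatives that were turned down

**Alternative 1:** Ring B is taken apart into three alkynes: the ring A aryl ether of a propynol, 3-[2-(benzyloxy)-6-({[tert-butyl(dimethyl)silyl]oxy}methyl)-3-chloro-4-methoxyphenoxy]prop-2-yn-1-ol (A2), dipropan-2-yl ethynylboronate (A3) and propyne (A4).
- Forward step: A2 and A3 exchange to a boron–oxygen tethered diyne, and a ruthenium-catalysed [2+2+2] cyclotrimerization with A4 closes ring B as the benzoxaborole A1, 4-[2-(benzyloxy)-6-({[tert-butyl(dimethyl)silyl]oxy}methyl)-3-chloro-4-methoxyphenoxy]-6-methyl-1-(propan-2-yloxy)-1,3-dihydro-2,1-benzoxaborole.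
- For it: three ring bonds form in one step, the tether fixes the positions of b1, b5 and b6, and the C–B bond is a direct precursor of the b5 phenol. On regiocontrol within ring B it is stronger than the chosen route, which never has to build ring B at all.
- Against it: the whole of ring A, including the chlorine between two oxygens, must be made beforehand by arene chemistry, so the real difficulty of the target is untouched. A2 is an alkynyl ether of a doubly ortho-substituted phenol, itself several steps, and such electron-rich alkynes are untested partners in this cyclotrimerization. Both carboxyls enter as CH2O groups, so two benzylic oxidations and a C–B oxidation must follow next to free phenols.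
- Comparison: more bonds per key step and a better precedented substrate class for the catalyst, but a much longer route overall. The chosen strategy buys ring B and spends its steps on ring A.

**Alternative 2:** Ring B is cut into the aryloxypyrone ester A6, methyl 4-[2-(benzyloxy)-3-chloro-4-methoxy-6-(methoxycarbonyl)phenoxy]-6-methyl-2-oxo-2H-pyran-3-carboxylate, and 1,1-dimethoxyethene (A7).
- Forward step: on heating, A7 adds across the pyrone diene; extrusion of the lactone bridge and loss of one alkoxy group give the 2-methoxybenzoate A5, methyl 3-(benzyloxy)-4-chloro-5-methoxy-2-[3-methoxy-2-(methoxycarbonyl)-5-methylphenoxy]benzoate.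
- For it: both carboxyls are at the right oxidation level, the regiochemistry of the cycloaddition is unambiguous, and electron-poor pyrone esters with ketene acetals are an established pairing. It is more convergent than the chosen route and its key step is more likely to work as drawn.
- Against it: the aryloxy donor on the pyrone lowers its reactivity as an electron-poor diene. The b5 oxygen arrives as a methyl ether that must be cleaved without touching the a1 methyl ether. A doubly ortho-substituted methyl ester on ring B must be saponified at the end. Above all, A6 needs the ready-made ring A phenol with chlorine between the oxygens, attached through a hindered hydroxyl.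
- Comparison: stronger on convergence and certainty of the key step. The chosen strategy offers a construction of ring A in which chlorine and the O-methyl group are placed by the inherent reactivity of a dione.

**Alternative 3:** Ring B is cut by a Danheiser benzannulation into the aryl alkynyl ether A9, tert-butyl({3-[2-(benzyloxy)-6-({[tert-butyl(dimethyl)silyl]oxy}methyl)-3-chloro-4-methoxyphenoxy]prop-2-yn-1-yl}oxy)dimethylsilane, and 3-methylcyclobut-2-en-1-one (A10).
- Forward step: heating opens A10 to a vinylketene, which undergoes (2+2) cycloaddition with A9; four-electron ring opening and six-electron electrocyclization give the phenol A8, 3-[2-(benzyloxy)-6-({[tert-butyl(dimethyl)silyl]oxy}methyl)-3-chloro-4-methoxyphenoxy]-2-({[tert-butyl(dimethyl)silyl]oxy}methyl)-5-methylphenol.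
- For it: no metal is needed, heteroatom-substituted alkynes are the best ketenophiles, the regiochemistry is intrinsic, and the b5 phenol is delivered free. On these points it is stronger than the chosen route.
- Against it: it shares the unsolved ring A and the hindered alkynyl ether with Alternative 1. A10 is volatile and must be prepared. Both carboxyls again start as silyloxymethyl groups, so two oxidations are needed late, one of them on an ortho-hydroxybenzyl position that ionizes easily.
- Comparison: an elegant ring B synthesis attached to a long ring A synthesis. The chosen route is shorter because the ring it constructs is the difficult one.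

Key step: step 5

## Route

Remark on the chemistry: 1, 3 and 8 are taken as commercial; every sp3 stereocentre in 6 and 9 to 14 is racemic or undefined, which is immaterial for an achiral target.

Step 1
Reactants: 1 methyl 2,6-dihydroxy-4-methylbenzoate
Product: 2 methyl 2-(benzyloxy)-6-hydroxy-4-methylbenzoate
Conditions: BnBr (1.0 equiv), K2CO3, acetone, reflux
Reagents that add atoms: benzyl bromide, BrCc1ccccc1
Why: Williamson etherification of a symmetric bis-phenol, so no regiochemistry arises. After the first alkylation the remaining hydroxyl is locked in a hydrogen bond to the ester carbonyl and reacts more slowly, so the mono-ether should predominate; dibenzyl ether and unreacted 1 are separable.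

Step 2
Reactants: 2 methyl 2-(benzyloxy)-6-hydroxy-4-methylbenzoate; 3 3-chloro-2-methylprop-1-ene
Product: 4 methyl 2-(benzyloxy)-4-methyl-6-[(2-methylprop-2-en-1-yl)oxy]benzoate
Conditions: K2CO3, KI (cat.), DMF, 60 °C
Reagents that add atoms: none
Why: Iodide-assisted Williamson etherification with an allylic chloride. The 2-methylallyl group is a masked acetonyl unit with no enolizable carbonyl, so nothing can condense with the neighbouring ester.

Step 3
Reactants: 4 methyl 2-(benzyloxy)-4-methyl-6-[(2-methylprop-2-en-1-yl)oxy]benzoate
Product: 5 2-(benzyloxy)-4-methyl-6-[(2-methylprop-2-en-1-yl)oxy]benzoic acid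
Conditions: KOH, MeOH/H2O, reflux; then aq. HCl, 0 °C
Reagents that add atoms: potassium hydroxide, [K+].[OH-]
Why: Saponification of a 2,6-dialkoxybenzoate, slow for steric reasons but clean under forcing conditions because the benzyl and allyl ethers are inert to aqueous hydroxide. Removing the ester here means no acylating group is left on ring B when the ketone appears.

Step 4
Reactants: 5 2-(benzyloxy)-4-methyl-6-[(2-methylprop-2-en-1-yl)oxy]benzoic acid
Product: 7 2-(benzyloxy)-4-methyl-6-(2-oxopropoxy)benzoic acid, via diol 6 (not isolated)
Conditions: K2OsO4·2H2O (2 mol %), NaIO4 (3 equiv), 2,6-lutidine, dioxane/H2O, rt; then aq. HCl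
Reagents that add atoms: sodium periodate, [Na+].[O-]I(=O)(=O)=O (oxygen of the new ketone, delivered by way of the osmium catalyst)
Why: Lemieux–Johnson cleavage: catalytic dihydroxylation of the 1,1-disubstituted alkene to diol 6 and periodate cleavage to the methyl ketone. The electron-rich arene, the benzyl ether and the carboxylate are not attacked by this oxidant pair.

Step 5
Reactants: 7 2-(benzyloxy)-4-methyl-6-(2-oxopropoxy)benzoic acid; 8 dimethyl (2E)-but-2-enedioate (dimethyl fumarate)
Product: 10 2-(benzyloxy)-6-{[(1R*,2S*)-2-(methoxycarbonyl)-4,6-dioxocyclohexyl]oxy}-4-methylbenzoic acid, via Michael adduct 9 (not isolated)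
Conditions: NaOMe (3.5 equiv), 8 (1.5 equiv), MeOH, 0 to 45 °C; then aq. HCl, 0 °C
Reagents that add atoms: none
Why: This is a base-mediated Michael–Claisen annulation, closest in type to the alkoxide condensation of methyl ketones with maleate or fumarate diesters that gives alkyl 3,5-dioxocyclohexanecarboxylates; the new element is the aryloxy group on the donor carbon. NaOMe first converts 7 into its carboxylate, which no enolate can acylate, and then reversibly into the enolate at the aryloxymethylene carbon, the more acidic alpha position because of the inductive pull of the aryloxy oxygen; conjugate addition to 8 forms a4–a3 and gives adduct 9. Proton transfer to the methyl ketone enolate is followed by a 6-(enolexo)-exo-trig Claisen acylation of the distal ester (a6–a1) with loss of methoxide, and deprotonation of the new 1,3-dione makes the sequence irreversible. Three selectivities are needed: addition through the oxygenated carbon and not the methyl group, which rests on the higher acidity and population of that enolate; six- rather than five-membered acylation, which rests on the distal ester giving the strain-free ring, as in the parent reaction; and ring closure before E1cB loss of the aryloxide from a4 by way of the a3 ester enolate, which rests on ketone enolates forming far more readily than ester enolates, on a moderate temperature, and on the product being held as a dione enolate that is not deprotonated again at a3. The two new stereocentres at a4 and a3 are both epimerizable under the conditions and should settle in the trans diequatorial arrangement; the product is racemic and both centres disappear on aromatization.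

Step 6
Reactants: 10 2-(benzyloxy)-6-{[(1R*,2S*)-2-(methoxycarbonyl)-4,6-dioxocyclohexyl]oxy}-4-methylbenzoic acid
Product: 11 2-(benzyloxy)-6-{[(1R*,6S*)-4-methoxy-6-(methoxycarbonyl)-2-oxocyclohex-3-en-1-yl]oxy}-4-methylbenzoic acid
Conditions: MeOH, TsOH·H2O (10 mol %), 3 Å MS, 40 °C
Reagents that add atoms: methanol, CO
Why: Acid-catalysed enol etherification of a cyclic 1,3-dione under equilibrating conditions. Methanol should end up on a1, the carbonyl flanked by a methylene, and not on a5, which is crowded and inductively disfavoured by the aryloxy-bearing a4. The doubly ortho-substituted benzoic acid does not undergo Fischer esterification under these conditions.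

Step 7
Reactants: 11 2-(benzyloxy)-6-{[(1R*,6S*)-4-methoxy-6-(methoxycarbonyl)-2-oxocyclohex-3-en-1-yl]oxy}-4-methylbenzoic acid
Product: 12 2-(benzyloxy)-6-{[(1R*,6S*)-3-chloro-4-methoxy-6-(methoxycarbonyl)-2-oxocyclohex-3-en-1-yl]oxy}-4-methylbenzoic acid
Conditions: NCS (1.05 equiv), CH2Cl2, 0 °C to rt
Reagents that add atoms: N-chlorosuccinimide, O=C1CCC(=O)N1Cl
Why: Electrophilic alpha-chlorination of a vinylogous ester at a6, the only carbon between the two oxygenated carbons. That enol-ether carbon is much more nucleophilic than ring B, which carries a deactivating carboxyl, so one equivalent at low temperature should chlorinate a6 only.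

Step 8
Reactants: 12 2-(benzyloxy)-6-{[(1R*,6S*)-3-chloro-4-methoxy-6-(methoxycarbonyl)-2-oxocyclohex-3-en-1-yl]oxy}-4-methylbenzoic acid
Product: 15 2-(benzyloxy)-6-[3-chloro-2-hydroxy-4-methoxy-6-(methoxycarbonyl)phenoxy]-4-methylbenzoic acid, via silyl dienol ether 13 (not isolated), via bromo ketone 14 (not isolated)
Conditions: TMSOTf (2.3 equiv), Et3N, CH2Cl2, 0 °C; NBS, THF, −78 °C; DBU, −78 °C to rt; aq. NH4Cl
Reagents that add atoms: none
Why: Soft enolization gives the silyl dienol ether 13 (and the silyl ester), NBS brominates its aryloxy-bearing terminus a4 to 14 with return of the vinylogous ester, and dehydrobromination across a4–a3 followed by tautomerization of the dienone gives the phenol (halogenation–dehydrohalogenation aromatization). Because a4 then carries both bromide and aryloxide, the elimination expels the far better leaving group and the ether is kept; a bromide placed at a2 instead would lead to the same arene.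

Step 9
Reactants: 15 2-(benzyloxy)-6-[3-chloro-2-hydroxy-4-methoxy-6-(methoxycarbonyl)phenoxy]-4-methylbenzoic acid
Product: 16 2-[3-chloro-2-hydroxy-4-methoxy-6-(methoxycarbonyl)phenoxy]-6-hydroxy-4-methylbenzoic acid
Conditions: BCl3 (5 equiv), C6HMe5 (3 equiv), CH2Cl2, −78 to −30 °C; then MeOH, H2O
Reagents that add atoms: none
Why: Lewis-acid debenzylation with pentamethylbenzene as a non-basic trap for the benzyl cation. The benzyl ether next to the carboxyl is activated by chelation, while the a1 methyl ether has no neighbouring carbonyl and should survive, as should the aryl chloride and the methyl ester.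

Step 10
Reactants: 16 2-[3-chloro-2-hydroxy-4-methoxy-6-(methoxycarbonyl)phenoxy]-6-hydroxy-4-methylbenzoic acid
Product: 17 2-(2-carboxy-3-hydroxy-5-methylphenoxy)-4-chloro-3-hydroxy-5-methoxybenzoic acid
Conditions: LiOH·H2O (6 equiv), THF/H2O, rt to 40 °C; then aq. HCl, 0 °C
Reagents that add atoms: lithium hydroxide, [Li+].[OH-]
Why: Saponification of a methyl benzoate with a single ortho substituent, which needs no forcing. The diacid is kept as its salt until a cold acidification, so the decarboxylation-prone ring B acid is never heated in acid.

## Compound list

1 | methyl 2,6-dihydroxy-4-methylbenzoate | COC(=O)c1c(O)cc(C)cc1O | starting material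
2 | methyl 2-(benzyloxy)-6-hydroxy-4-methylbenzoate | COC(=O)c1c(O)cc(C)cc1OCc1ccccc1 | intermediate
3 | 3-chloro-2-methylprop-1-ene | CC(=C)CCl | starting material
4 | methyl 2-(benzyloxy)-4-methyl-6-[(2-methylprop-2-en-1-yl)oxy]benzoate | COC(=O)c1c(OCC(C)=C)cc(C)cc1OCc1ccccc1 | intermediate
5 | 2-(benzyloxy)-4-methyl-6-[(2-methylprop-2-en-1-yl)oxy]benzoic acid | OC(=O)c1c(OCC(C)=C)cc(C)cc1OCc1ccccc1 | intermediate
6 | 2-(benzyloxy)-6-(2,3-dihydroxy-2-methylpropoxy)-4-methylbenzoic acid (racemic) | OC(=O)c1c(OCC(C)(O)CO)cc(C)cc1OCc1ccccc1 | intermediate (not isolated)
7 | 2-(benzyloxy)-4-methyl-6-(2-oxopropoxy)benzoic acid | CC(=O)COc1cc(C)cc(OCc2ccccc2)c1C(=O)O | intermediate (precursor of the key step)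
8 | dimethyl (2E)-but-2-enedioate | COC(=O)/C=C/C(=O)OC | starting material
9 | dimethyl 2-{1-[3-(benzyloxy)-2-carboxy-5-methylphenoxy]-2-oxopropyl}butanedioate (mixture of diastereomers, racemic) | COC(=O)CC(C(=O)OC)C(Oc1cc(C)cc(OCc2ccccc2)c1C(=O)O)C(C)=O | intermediate (not isolated)
10 | 2-(benzyloxy)-6-{[(1R*,2S*)-2-(methoxycarbonyl)-4,6-dioxocyclohexyl]oxy}-4-methylbenzoic acid (trans, racemic, one enantiomer drawn) | O=C1CC(=O)[C@H](Oc2cc(C)cc(OCc3ccccc3)c2C(=O)O)[C@@H](C(=O)OC)C1 | intermediate (product of the key step)
11 | 2-(benzyloxy)-6-{[(1R*,6S*)-4-methoxy-6-(methoxycarbonyl)-2-oxocyclohex-3-en-1-yl]oxy}-4-methylbenzoic acid (trans, racemic) | COC1=CC(=O)[C@H](Oc2cc(C)cc(OCc3ccccc3)c2C(=O)O)[C@@H](C(=O)OC)C1 | intermediate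
12 | 2-(benzyloxy)-6-{[(1R*,6S*)-3-chloro-4-methoxy-6-(methoxycarbonyl)-2-oxocyclohex-3-en-1-yl]oxy}-4-methylbenzoic acid (trans, racemic) | COC1=C(Cl)C(=O)[C@H](Oc2cc(C)cc(OCc3ccccc3)c2C(=O)O)[C@@H](C(=O)OC)C1 | intermediate
13 | trimethylsilyl 2-(benzyloxy)-6-({3-chloro-4-methoxy-6-(methoxycarbonyl)-2-[(trimethylsilyl)oxy]cyclohexa-1,3-dien-1-yl}oxy)-4-methylbenzoate (racemic) | COC(=O)C1CC(OC)=C(Cl)C(O[Si](C)(C)C)=C1Oc1cc(C)cc(OCc2ccccc2)c1C(=O)O[Si](C)(C)C | intermediate (not isolated)
14 | trimethylsilyl 2-(benzyloxy)-6-{[1-bromo-3-chloro-4-methoxy-6-(methoxycarbonyl)-2-oxocyclohex-3-en-1-yl]oxy}-4-methylbenzoate (mixture of diastereomers) | COC(=O)C1CC(OC)=C(Cl)C(=O)C1(Br)Oc1cc(C)cc(OCc2ccccc2)c1C(=O)O[Si](C)(C)C | intermediate (not isolated)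
15 | 2-(benzyloxy)-6-[3-chloro-2-hydroxy-4-methoxy-6-(methoxycarbonyl)phenoxy]-4-methylbenzoic acid | COC(=O)c1cc(OC)c(Cl)c(O)c1Oc1cc(C)cc(OCc2ccccc2)c1C(=O)O | intermediate
16 | 2-[3-chloro-2-hydroxy-4-methoxy-6-(methoxycarbonyl)phenoxy]-6-hydroxy-4-methylbenzoic acid | COC(=O)c1cc(OC)c(Cl)c(O)c1Oc1cc(C)cc(O)c1C(=O)O | intermediate
17 | 2-(2-carboxy-3-hydroxy-5-methylphenoxy)-4-chloro-3-hydroxy-5-methoxybenzoic acid | COc1cc(C(=O)O)c(Oc2cc(C)cc(O)c2C(=O)O)c(O)c1Cl | target

## Step count and least certain steps

Total step count: 10. Longest linear sequence: 10 steps, from 1 to 17.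

**Step 5 (key step).**
- Most likely failure: elimination of the aryloxide from the open-chain adduct before the ring closes. The hydrogen on a3 is alpha to an ester and the aryloxy group on a4 is beta to it, so an E1cB pathway competes with the Claisen closure. A second failure is conjugate addition through the methyl group of the ketone, which would lead to the isomeric dione.
- Fallback, from 7 back to 11: 8 is replaced by its commercial half ester, monomethyl fumarate, used as the sodium salt with NaOMe in MeOH at reflux. The enolate then adds to the carbon that bears the carboxylate (beta to the ester), so a3 carries CO2− and its hydrogen can no longer be removed. The elimination is closed off by structure and is not merely outrun, and only one ester is left to be acylated. The product should be 2-(benzyloxy)-6-{[(1R*,2S*)-2-carboxy-4,6-dioxocyclohexyl]oxy}-4-methylbenzoic acid F1. Under the conditions of step 6, run longer, the aliphatic acid of F1 is Fischer-esterified while the dione is etherified and the hindered ring B acid stays free, which gives 11. The price is a less electrophilic, anionic acceptor.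

**Step 6.**
- Most likely failure: poor regioselectivity of enol ether formation. The two carbonyls differ only in their neighbours, and an equilibrium mixture with the a5 enol ether would put the methyl group on the wrong oxygen.
- Fallback, from 10 back to 17: the methylation is moved to the aromatic stage, where the two oxygens differ more.
  - Dione 10 is chlorinated with NCS at 0 °C to 2-(benzyloxy)-6-{[(1R*,2S*)-5-chloro-2-(methoxycarbonyl)-4,6-dioxocyclohexyl]oxy}-4-methylbenzoic acid F2.
  - F2 is aromatized by the silylation, bromination and base sequence of step 8 to 2-(benzyloxy)-6-[3-chloro-2,4-dihydroxy-6-(methoxycarbonyl)phenoxy]-4-methylbenzoic acid F3.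
  - MeI (2.2 equiv) and K2CO3 in acetone methylate the carboxylate and the less hindered a1 phenol, which has a hydrogen on one side where the a5 phenol has the aryloxy group. This gives methyl 2-(benzyloxy)-6-[3-chloro-2-hydroxy-4-methoxy-6-(methoxycarbonyl)phenoxy]-4-methylbenzoate F4.
  - BCl3 with pentamethylbenzene gives methyl 2-[3-chloro-2-hydroxy-4-methoxy-6-(methoxycarbonyl)phenoxy]-6-hydroxy-4-methylbenzoate F5.
  - LiOH in aqueous DMSO at 80 °C hydrolyses both esters, the hindered one included, to 17.

**Step 8.**
- Most likely failure: loss of the aryloxy group by base-induced elimination from 12 or 14 in competition with loss of bromide, or bromination on ring B instead of on the dienol ether. Either would give an arene without the ether link or with an extra halogen.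
- Fallback, from 12 back to 15: the silyl dienol ether 13 is made as before, freed of ammonium salts, and dehydrogenated with DDQ in the presence of 2,6-lutidine in CH2Cl2 at 0 °C. Hydride abstraction and loss of the silyl group give the dienone, which tautomerizes to 15 on aqueous work-up. No halogen and no strong base are involved, and no new isolated compound is made.

**Step 9.**
- Most likely failure: cleavage of the a1 methyl ether, or protodecarboxylation of the ring B acid under the Lewis and protic acid present.
- Fallback, from 15 back to 16: hydrogenolysis of the benzyl ether with H2 (1 atm) over Pd/C in EtOAc at rt, stopped at full conversion to limit reductive loss of chlorine. No new compound is made.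

## Further compounds

F1 | step 5 | 2-(benzyloxy)-6-{[(1R*,2S*)-2-carboxy-4,6-dioxocyclohexyl]oxy}-4-methylbenzoic acid (trans, racemic) | O=C1CC(=O)[C@H](Oc2cc(C)cc(OCc3ccccc3)c2C(=O)O)[C@@H](C(=O)O)C1
F2 | step 6 | 2-(benzyloxy)-6-{[(1R*,2S*)-5-chloro-2-(methoxycarbonyl)-4,6-dioxocyclohexyl]oxy}-4-methylbenzoic acid (trans, racemic, chlorinated carbon undefined) | O=C1C(Cl)C(=O)[C@H](Oc2cc(C)cc(OCc3ccccc3)c2C(=O)O)[C@@H](C(=O)OC)C1
F3 | step 6 | 2-(benzyloxy)-6-[3-chloro-2,4-dihydroxy-6-(methoxycarbonyl)phenoxy]-4-methylbenzoic acid | COC(=O)c1cc(O)c(Cl)c(O)c1Oc1cc(C)cc(OCc2ccccc2)c1C(=O)O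
F4 | step 6 | methyl 2-(benzyloxy)-6-[3-chloro-2-hydroxy-4-methoxy-6-(methoxycarbonyl)phenoxy]-4-methylbenzoate | COC(=O)c1cc(OC)c(Cl)c(O)c1Oc1cc(C)cc(OCc2ccccc2)c1C(=O)OC
F5 | step 6 | methyl 2-[3-chloro-2-hydroxy-4-methoxy-6-(methoxycarbonyl)phenoxy]-6-hydroxy-4-methylbenzoate | COC(=O)c1cc(OC)c(Cl)c(O)c1Oc1cc(C)cc(O)c1C(=O)OC
F0 | step 8 | none | none
F0 | step 9 | none | none
A1 | alternative 1 | 4-[2-(benzyloxy)-6-({[tert-butyl(dimethyl)silyl]oxy}methyl)-3-chloro-4-methoxyphenoxy]-6-methyl-1-(propan-2-yloxy)-1,3-dihydro-2,1-benzoxaborole | CC(C)OB1OCc2c1cc(C)cc2Oc1c(CO[Si](C)(C)C(C)(C)C)cc(OC)c(Cl)c1OCc1ccccc1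
A2 | alternative 1 | 3-[2-(benzyloxy)-6-({[tert-butyl(dimethyl)silyl]oxy}methyl)-3-chloro-4-methoxyphenoxy]prop-2-yn-1-ol | OCC#COc1c(CO[Si](C)(C)C(C)(C)C)cc(OC)c(Cl)c1OCc1ccccc1
A3 | alternative 1 | dipropan-2-yl ethynylboronate | C#CB(OC(C)C)OC(C)C
A4 | alternative 1 | propyne | CC#C
A5 | alternative 2 | methyl 3-(benzyloxy)-4-chloro-5-methoxy-2-[3-methoxy-2-(methoxycarbonyl)-5-methylphenoxy]benzoate | COC(=O)c1c(OC)cc(C)cc1Oc1c(C(=O)OC)cc(OC)c(Cl)c1OCc1ccccc1
A6 | alternative 2 | methyl 4-[2-(benzyloxy)-3-chloro-4-methoxy-6-(methoxycarbonyl)phenoxy]-6-methyl-2-oxo-2H-pyran-3-carboxylate | COC(=O)C1=C(Oc2c(C(=O)OC)cc(OC)c(Cl)c2OCc2ccccc2)C=C(C)OC1=O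
A7 | alternative 2 | 1,1-dimethoxyethene | COC(=C)OC
A8 | alternative 3 | 3-[2-(benzyloxy)-6-({[tert-butyl(dimethyl)silyl]oxy}methyl)-3-chloro-4-methoxyphenoxy]-2-({[tert-butyl(dimethyl)silyl]oxy}methyl)-5-methylphenol | COc1cc(CO[Si](C)(C)C(C)(C)C)c(Oc2cc(C)cc(O)c2CO[Si](C)(C)C(C)(C)C)c(OCc2ccccc2)c1Cl
A9 | alternative 3 | tert-butyl({3-[2-(benzyloxy)-6-({[tert-butyl(dimethyl)silyl]oxy}methyl)-3-chloro-4-methoxyphenoxy]prop-2-yn-1-yl}oxy)dimethylsilane | CC(C)(C)[Si](C)(C)OCC#COc1c(CO[Si](C)(C)C(C)(C)C)cc(OC)c(Cl)c1OCc1ccccc1
A10 | alternative 3 | 3-methylcyclobut-2-en-1-one | CC1=CC(=O)C1
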